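The hydroazulene is disconnected at the ring-fusion bond C3a–C8a and at C4–C5 (azulene numbering). This splits the seven-membered ring into a five-carbon unit C5–C6(Me)=C7–C8–C8a, drawn as a cis-isopropenylcyclopropane with C8a quaternary, and a two-carbon unit C3a–C4, a silyl alkyne tied to C8a through C1–C2–C3. One Rh(I)-catalysed intramolecular [5+2] cycloaddition closes the cyclopentane and the cycloheptadiene, leaves the C6=C7 alkene where the target has it, carries the cyclopropane stereocentre into quaternary C8a and puts an oxidisable silicon on C4. The precursor is an acyclic-chain cyclopropyl diol whose stereocentres all descend from one catalyst-set carbinol (C1).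

Key step: step 9

Remark on numbering: all bicyclic compounds use the azulene numbering of the target: C1 (angelate carbinol), C2, C3 (tertiary carbinol with isopropyl), C3a (ring-fusion CH), C4 (anisoate carbinol), C5, C6 (methyl-bearing alkene carbon), C7, C8, C8a (quaternary, methyl).

Assumption: the zinc–ProPhenol aldol of step 6 is taken to give the (5R) carbinol with the (S,S)-ligand. Should the opposite sense be found, the (R,R)-ligand is used and nothing else changes.

Step 1
Reactants: 1 methacrolein; 2 ethyl 2-[bis(2,2,2-trifluoroethoxy)phosphoryl]propanoate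
Product: 4 ethyl (2Z)-2,4-dimethylpenta-2,4-dienoate, via potassium phosphonate carbanion 3 (not isolated)
Conditions: KHMDS, 18-crown-6, THF, −78 °C; then 1
Reagents that add atoms: none
Why: Still–Gennari olefination, in which fast elimination from the kinetic adduct of the trifluoroethyl phosphonate should place the ester cis to the isopropenyl group (Z).

Step 2
Reactants: 4 ethyl (2Z)-2,4-dimethylpenta-2,4-dienoate
Product: 5 (2Z)-2,4-dimethylpenta-2,4-dien-1-ol
Conditions: DIBAL-H (2.2 equiv), CH2Cl2, −78 °C; Rochelle salt work-up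
Reagents that add atoms: none
Why: DIBAL-H 1,2-reduction of the enoate to the allylic alcohol, which should leave the alkene geometry untouched.

Step 3
Reactants: 5 (2Z)-2,4-dimethylpenta-2,4-dien-1-ol
Product: 6 (2Z)-2,4-dimethylpenta-2,4-dienal
Conditions: Dess–Martin periodinane, NaHCO3, CH2Cl2, 0 °C; solution used at once
Reagents that add atoms: none
Why: Buffered Dess–Martin oxidation is neutral and cold, so Z-to-E isomerisation of the enal should be avoided.

Step 4
Reactants: 7 ethynylmagnesium bromide; 8 benzyl(chloro)dimethylsilane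
Product: 9 benzyl(ethynyl)dimethylsilane
Conditions: THF, 0 °C to rt
Reagents that add atoms: none
Why: Grignard substitution at the Si–Cl bond gives the alkyne with a silyl group that can later be oxidised under Tamao conditions.

Step 5
Reactants: 9 benzyl(ethynyl)dimethylsilane; 10 N-methoxy-N-methylacetamide
Product: 12 4-[benzyl(dimethyl)silyl]but-3-yn-2-one, via lithium acetylide 11 (not isolated)
Conditions: n-BuLi, THF, −78 °C; then 10, −78 to 0 °C; aq NH4Cl
Reagents that add atoms: none
Why: Weinreb ketone synthesis, in which the chelated tetrahedral adduct should prevent a second addition of the acetylide.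

Step 6
Reactants: 6 (2Z)-2,4-dimethylpenta-2,4-dienal; 12 4-[benzyl(dimethyl)silyl]but-3-yn-2-one
Product: 13 (5R,6Z)-1-[benzyl(dimethyl)silyl]-5-hydroxy-6,8-dimethylnona-6,8-dien-1-yn-3-one
Conditions: (S,S)-ProPhenol (10 mol %), Et2Zn (20 mol %), 4 Å MS, THF, 0 °C
Reagents that add atoms: none
Why: Direct catalytic asymmetric aldol of a methyl ynone with the dinuclear zinc–ProPhenol catalyst, which forms the zinc ynone enolate and should deliver it to one face of the α-branched enal, so that the carbinol (future C1) is set by the catalyst.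

Step 7
Reactants: 13 (5R,6Z)-1-[benzyl(dimethyl)silyl]-5-hydroxy-6,8-dimethylnona-6,8-dien-1-yn-3-one
Product: 15 (3R,5R,6Z)-1-[benzyl(dimethyl)silyl]-6,8-dimethyl-3-(propan-2-yl)nona-6,8-dien-1-yne-3,5-diol, via chloromagnesium alkoxide 14 (not isolated)
Conditions: i-PrMgCl (3.5 equiv), CH2Cl2–THF, −78 °C; aq NH4Cl
Reagents that add atoms: isopropylmagnesium chloride CC(C)[Mg]Cl
Why: Chelation-controlled Grignard addition (Cram-chelate 1,3-induction), in which the magnesium alkoxide chelates the ynone carbonyl in a six-membered half-chair with the dienyl group equatorial and the isopropyl group adds axially, so that the alkynyl arm stays equatorial and C3 should be set as R (hydroxyls syn along the chain that runs into the alkyne).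

Step 8
Reactants: 15 (3R,5R,6Z)-1-[benzyl(dimethyl)silyl]-6,8-dimethyl-3-(propan-2-yl)nona-6,8-dien-1-yne-3,5-diol
Product: 17 (1R,3R)-5-[benzyl(dimethyl)silyl]-1-[(1R,2R)-1-methyl-2-(prop-1-en-2-yl)cyclopropyl]-3-(propan-2-yl)pent-4-yne-1,3-diol (isopropenyl cis to the carbinol chain), via zinc alkoxide 16 (not isolated)
Conditions: Et2Zn (4 equiv), CH2I2 (4 equiv), CH2Cl2, −10 to 0 °C; aq NH4Cl
Reagents that add atoms: diiodomethane ICI
Why: Hydroxyl-directed Simmons–Smith (Furukawa) cyclopropanation, in which A(1,3) strain with the cis isopropenyl group holds the carbinol hydrogen in the alkene plane and the zinc alkoxide delivers CH2 to the face that carries the oxygen, which should set both cyclopropane centres (1R,2R) from the carbinol while the undirected 1,1-disubstituted alkene and the alkyne are left alone.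

Step 9
Reactants: 17 (1R,3R)-5-[benzyl(dimethyl)silyl]-1-[(1R,2R)-1-methyl-2-(prop-1-en-2-yl)cyclopropyl]-3-(propan-2-yl)pent-4-yne-1,3-diol
Product: 18 (1R,3R,8aR)-4-[benzyl(dimethyl)silyl]-6,8a-dimethyl-3-(propan-2-yl)-1,2,3,5,8,8a-hexahydroazulene-1,3-diol
Conditions: [Rh(CO)2Cl]2 (5 mol %), 1,2-dichloroethane, 70 °C
Reagents that add atoms: none
Why: Rh(I) binds the isopropenyl group and inserts into the adjacent, more substituted cyclopropane bond (C7–C8a of the product) to give a σ-alkyl/π-allyl rhodacycle, the tethered alkyne inserts into the Rh–C8a bond (forming C3a–C8a), and reductive elimination joins the alkenyl carbon C4 to the allyl terminus C5 and releases Rh(I). The closest known reaction type is the Wender-type Rh(I)-catalysed intramolecular vinylcyclopropane [5+2] cycloaddition, in the variant in which the two-carbon partner is tethered to the cyclopropane carbon cis to the vinyl group. The cyclopentane closes by migratory insertion through the three-atom C1–C2–C3 tether (5-exo with respect to the alkyne), and the cycloheptadiene closes by the metal-mediated union of the five-carbon unit C5–C6=C7–C8–C8a with the alkyne C3a≡C4, the C6=C7 alkene being cis by ring size. No new stereocentre is created: C8a keeps its configuration because Rh replaces C7 and C3a then replaces Rh, each with retention, the cyclopropane CH centre becomes sp2, and C1 and C3 are spectators. The step needs cleavage of the proximal C7–C8a bond instead of the distal C7–C8 bond (which would lead to a bridged isomer) and [5+2] instead of [3+2] reductive elimination; the cis relation of tether and isopropenyl group, the short tether that reaches only the Rh–C8a bond, and the free hydroxyl at C1 (a poor leaving group toward β-oxygen elimination) should secure this. The alkyne is flanked by a fully substituted carbinol and silicon and is the weak point, so a small CO-ligated neutral Rh(I) source and mild heating are chosen.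

Step 10
Reactants: 18 (1R,3R,8aR)-4-[benzyl(dimethyl)silyl]-6,8a-dimethyl-3-(propan-2-yl)-1,2,3,5,8,8a-hexahydroazulene-1,3-diol; 19 angelic acid [(2Z)-2-methylbut-2-enoic acid]
Product: 21 (1R,3R,8aR)-4-[benzyl(dimethyl)silyl]-3-hydroxy-6,8a-dimethyl-3-(propan-2-yl)-1,2,3,5,8,8a-hexahydroazulen-1-yl (2Z)-2-methylbut-2-enoate, via mixed Yamaguchi anhydride 20 (not isolated)
Conditions: 19, 2,4,6-trichlorobenzoyl chloride, Et3N, toluene, rt; then 18, 75 °C
Reagents that add atoms: none
Why: Yamaguchi esterification without a nucleophilic catalyst should acylate the secondary C1 hydroxyl only, leave the tertiary C3 hydroxyl free and keep the Z geometry of the angelate.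

Step 11
Reactants: 21 (1R,3R,8aR)-4-[benzyl(dimethyl)silyl]-3-hydroxy-6,8a-dimethyl-3-(propan-2-yl)-1,2,3,5,8,8a-hexahydroazulen-1-yl (2Z)-2-methylbut-2-enoate
Product: 23 (1R,3R,3aR,8aR)-3-hydroxy-6,8a-dimethyl-4-oxo-3-(propan-2-yl)-1,2,3,3a,4,5,8,8a-octahydroazulen-1-yl (2Z)-2-methylbut-2-enoate, via cyclic siloxane 22 (not isolated)
Conditions: TBAF, THF, 0 °C; then 30% H2O2, KHCO3, MeOH–THF, rt
Reagents that add atoms: hydrogen peroxide OO
Why: Tamao–Fleming oxidation of the alkenyl benzyldimethylsilane, in which fluoride removes the benzyl group, the C3 alkoxide captures silicon, peroxide-induced migration of C4 from Si to O and hydrolysis give the C4 enol, and ketonisation should place hydrogen on C3a from the β face, away from the angular methyl and the α-disposed O–Si bridge, which is also the more stable trans-fused epimer (C4 cis to OH and not to isopropyl on C3).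

Step 12
Reactants: 23 (1R,3R,3aR,8aR)-3-hydroxy-6,8a-dimethyl-4-oxo-3-(propan-2-yl)-1,2,3,3a,4,5,8,8a-octahydroazulen-1-yl (2Z)-2-methylbut-2-enoate
Product: 24 (1R,3R,3aS,4S,8aR)-3,4-dihydroxy-6,8a-dimethyl-3-(propan-2-yl)-1,2,3,3a,4,5,8,8a-octahydroazulen-1-yl (2Z)-2-methylbut-2-enoate
Conditions: Me4NBH(OAc)3, MeCN–AcOH (1:1), −20 °C
Reagents that add atoms: none
Why: Evans–Saksena hydroxyl-directed reduction, in which the triacetoxyborohydride exchanges onto the C3 hydroxyl and delivers hydride intramolecularly through a chair-like six-membered transition state that the puckered cyclopentane allows on one face of C4 only, which should give the 4S alcohol (1,3-anti to the C3 hydroxyl).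

Step 13
Reactants: 24 (1R,3R,3aS,4S,8aR)-3,4-dihydroxy-6,8a-dimethyl-3-(propan-2-yl)-1,2,3,3a,4,5,8,8a-octahydroazulen-1-yl (2Z)-2-methylbut-2-enoate; 25 4-methoxybenzoyl chloride
Product: 26 (1R,3R,3aS,4S,8aR)-3-hydroxy-6,8a-dimethyl-1-{[(2Z)-2-methylbut-2-enoyl]oxy}-3-(propan-2-yl)-1,2,3,3a,4,5,8,8a-octahydroazulen-4-yl 4-methoxybenzoate (CNP0204191.1)
Conditions: Et3N, DMAP (cat.), CH2Cl2, 0 °C to rt
Reagents that add atoms: none
Why: DMAP-catalysed acylation with the acid chloride should be selective for the single secondary alcohol over the hindered tertiary one.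

Compound list
1 | methacrolein | C=C(C)C=O | starting material
2 | ethyl 2-[bis(2,2,2-trifluoroethoxy)phosphoryl]propanoate | CCOC(=O)C(C)P(=O)(OCC(F)(F)F)OCC(F)(F)F | starting material
3 | potassium phosphonate carbanion of 2 | CCOC(=O)[C-](C)P(=O)(OCC(F)(F)F)OCC(F)(F)F.[K+] | intermediate
4 | ethyl (2Z)-2,4-dimethylpenta-2,4-dienoate | C=C(C)\C=C(C)/C(=O)OCC | intermediate
5 | (2Z)-2,4-dimethylpenta-2,4-dien-1-ol | C=C(C)\C=C(C)/CO | intermediate
6 | (2Z)-2,4-dimethylpenta-2,4-dienal | C=C(C)\C=C(C)/C=O | intermediate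
7 | ethynylmagnesium bromide | C#C[Mg]Br | starting material
8 | benzyl(chloro)dimethylsilane | C[Si](C)(Cl)Cc1ccccc1 | starting material
9 | benzyl(ethynyl)dimethylsilane | C#C[Si](C)(C)Cc1ccccc1 | intermediate
10 | N-methoxy-N-methylacetamide | CC(=O)N(C)OC | starting material
11 | lithium acetylide of 9 | [Li]C#C[Si](C)(C)Cc1ccccc1 | intermediate
12 | 4-[benzyl(dimethyl)silyl]but-3-yn-2-one | CC(=O)C#C[Si](C)(C)Cc1ccccc1 | intermediate
13 | (5R,6Z)-1-[benzyl(dimethyl)silyl]-5-hydroxy-6,8-dimethylnona-6,8-dien-1-yn-3-one | C=C(C)\C=C(C)/[C@H](O)CC(=O)C#C[Si](C)(C)Cc1ccccc1 | intermediate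
14 | chloromagnesium alkoxide of 13 | C=C(C)\C=C(C)/[C@H](O[Mg]Cl)CC(=O)C#C[Si](C)(C)Cc1ccccc1 | intermediate
15 | (3R,5R,6Z)-1-[benzyl(dimethyl)silyl]-6,8-dimethyl-3-(propan-2-yl)nona-6,8-dien-1-yne-3,5-diol | C=C(C)\C=C(C)/[C@H](O)C[C@@](O)(C(C)C)C#C[Si](C)(C)Cc1ccccc1 | intermediate
16 | bis(ethylzinc) alkoxide of 15 | C=C(C)\C=C(C)/[C@H](O[Zn]CC)C[C@@](O[Zn]CC)(C(C)C)C#C[Si](C)(C)Cc1ccccc1 | intermediate
17 | (1R,3R)-5-[benzyl(dimethyl)silyl]-1-[(1R,2R)-1-methyl-2-(prop-1-en-2-yl)cyclopropyl]-3-(propan-2-yl)pent-4-yne-1,3-diol | C=C(C)[C@H]1C[C@@]1(C)[C@H](O)C[C@@](O)(C(C)C)C#C[Si](C)(C)Cc1ccccc1 | intermediate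
18 | (1R,3R,8aR)-4-[benzyl(dimethyl)silyl]-6,8a-dimethyl-3-(propan-2-yl)-1,2,3,5,8,8a-hexahydroazulene-1,3-diol | O[C@@H]1C[C@@](O)(C(C)C)C2=C([Si](C)(C)Cc3ccccc3)CC(C)=CC[C@]21C | intermediate
19 | angelic acid, (2Z)-2-methylbut-2-enoic acid | C/C=C(/C)C(=O)O | starting material
20 | (2Z)-2-methylbut-2-enoic 2,4,6-trichlorobenzoic anhydride | C/C=C(/C)C(=O)OC(=O)c1c(Cl)cc(Cl)cc1Cl | intermediate
21 | (1R,3R,8aR)-4-[benzyl(dimethyl)silyl]-3-hydroxy-6,8a-dimethyl-3-(propan-2-yl)-1,2,3,5,8,8a-hexahydroazulen-1-yl (2Z)-2-methylbut-2-enoate | C/C=C(/C)C(=O)O[C@@H]1C[C@@](O)(C(C)C)C2=C([Si](C)(C)Cc3ccccc3)CC(C)=CC[C@]21C | intermediate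
22 | cyclic siloxane of 21 (C3–O–SiMe2–C4 bridge, benzyl lost) | C/C=C(/C)C(=O)O[C@@H]1C[C@]2(C(C)C)O[Si](C)(C)C3=C2[C@@]1(C)CC=C(C)C3 | intermediate
23 | (1R,3R,3aR,8aR)-3-hydroxy-6,8a-dimethyl-4-oxo-3-(propan-2-yl)-1,2,3,3a,4,5,8,8a-octahydroazulen-1-yl (2Z)-2-methylbut-2-enoate | C/C=C(/C)C(=O)O[C@@H]1C[C@@](O)(C(C)C)[C@@H]2C(=O)CC(C)=CC[C@]21C | intermediate
24 | (1R,3R,3aS,4S,8aR)-3,4-dihydroxy-6,8a-dimethyl-3-(propan-2-yl)-1,2,3,3a,4,5,8,8a-octahydroazulen-1-yl (2Z)-2-methylbut-2-enoate | C/C=C(/C)C(=O)O[C@@H]1C[C@@](O)(C(C)C)[C@@H]2[C@@H](O)CC(C)=CC[C@]21C | intermediate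
25 | 4-methoxybenzoyl chloride | COc1ccc(cc1)C(Cl)=O | starting material
26 | (1R,3R,3aS,4S,8aR)-3-hydroxy-6,8a-dimethyl-1-{[(2Z)-2-methylbut-2-enoyl]oxy}-3-(propan-2-yl)-1,2,3,3a,4,5,8,8a-octahydroazulen-4-yl 4-methoxybenzoate | C/C=C(/C)C(=O)O[C@@H]1C[C@@](O)(C(C)C)[C@@H]2[C@@H](OC(=O)c3ccc(OC)cc3)CC(C)=CC[C@]21C | target

Total step count: 13. Longest linear sequence: 11 steps (steps 1–3 and 6–13); steps 4–5 are a two-step side branch.

Steps most likely to fail

Step 9. Insertion of the alkyne, which is flanked by a fully substituted carbinol and by silicon, into the tertiary alkyl–rhodium bond may be too slow. Opening of the distal cyclopropane bond, [3+2]-type reductive elimination or a thermal homodienyl hydrogen shift of the cis-vinylcyclopropane could then take over. The fallback sets out from 13 and comes back at 18. It keeps the same [5+2] bond formation but uses the less hindered, electron-poor ynone as the two-carbon partner and adds the isopropyl group afterwards on the bicycle, which also removes the acyclic 1,3-induction of step 7. Hydroxyl-directed Simmons–Smith cyclopropanation of 13 (Et2Zn, CH2I2) would give (5R)-1-[benzyl(dimethyl)silyl]-5-hydroxy-5-[(1R,2R)-1-methyl-2-(prop-1-en-2-yl)cyclopropyl]pent-1-yn-3-one F1. Silylation (TESCl, imidazole), which blocks oxa-Michael closure, would give the triethylsilyl ether F2. Rh(I)-catalysed [5+2] cycloaddition of this ynone would give the bicyclic dienone (1R,8aR)-4-[benzyl(dimethyl)silyl]-6,8a-dimethyl-1-[(triethylsilyl)oxy]-1,2,8,8a-tetrahydroazulen-3(5H)-one F3. Addition of i-PrMgCl/CeCl3 to the cyclopentanone from the β face, opposite the angular methyl and the C1 silyloxy group, would give the tertiary alcohol F4. Removal of the silyl ether (PPTS, MeOH) returns 18.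

Step 11. The tertiary β-ketol may be lost by retro-aldol cleavage or dehydration under the basic peroxide conditions, the C6=C7 alkene may drift into conjugation with the new ketone, or the enol may be protonated from the wrong face at C3a. The fallback sets out from 18 and comes back at 23, and reaches the ketone under neutral conditions. Protodesilylation of 18 (TBAF, THF, 60 °C) would give (1R,3R,8aR)-6,8a-dimethyl-3-(propan-2-yl)-1,2,3,5,8,8a-hexahydroazulene-1,3-diol F5. Yamaguchi esterification with 19 as in step 10 would give its C1 angelate F6. Hydroxyl-directed epoxidation of the C3a=C4 alkene (VO(acac)2, t-BuOOH) would give the α-epoxide F7, chemoselectively over the C6=C7 alkene. Titanocene(III)-mediated radical opening at the tertiary carbon (Cp2TiCl2 cat., Mn, collidine hydrochloride, 1,4-cyclohexadiene) would give the anti-Markovnikov C4 alcohol (1R,3R,3aS,4R,8aR)-3,4-dihydroxy-6,8a-dimethyl-3-(propan-2-yl)-1,2,3,3a,4,5,8,8a-octahydroazulen-1-yl (2Z)-2-methylbut-2-enoate F8, with hydrogen delivered to C3a anti to the titanium-bound oxygen. Buffered Dess–Martin oxidation of F8 returns 23.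

Step 6. Enantio-induction may be low with this α-branched Z-enal, or the enal may isomerise from Z to E in the presence of the zinc catalyst. The fallback sets out from 6 and comes back at 13, and replaces catalyst control by a separable auxiliary. Titanium enolate aldol (TiCl4, i-Pr2NEt, CH2Cl2, −78 °C) of N-acetyl-(4S)-4-(propan-2-yl)-1,3-thiazolidine-2-thione with 6 would give (3R,4Z)-3-hydroxy-4,6-dimethyl-1-[(4S)-4-(propan-2-yl)-2-sulfanylidene-1,3-thiazolidin-3-yl]hepta-4,6-dien-1-one F9, purified from its diastereomer by chromatography (the antipodal auxiliary is used if the other diastereomer predominates). Displacement of the auxiliary with N,O-dimethylhydroxylamine hydrochloride and imidazole would give the Weinreb amide (3R,4Z)-3-hydroxy-N-methoxy-N,4,6-trimethylhepta-4,6-dienamide F10. Addition of excess lithium acetylide 11 (THF, −78 to 0 °C) returns 13.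

Further compounds
F1 | step 9 | (5R)-1-[benzyl(dimethyl)silyl]-5-hydroxy-5-[(1R,2R)-1-methyl-2-(prop-1-en-2-yl)cyclopropyl]pent-1-yn-3-one | C=C(C)[C@H]1C[C@@]1(C)[C@H](O)CC(=O)C#C[Si](C)(C)Cc1ccccc1
F2 | step 9 | (5R)-1-[benzyl(dimethyl)silyl]-5-[(1R,2R)-1-methyl-2-(prop-1-en-2-yl)cyclopropyl]-5-[(triethylsilyl)oxy]pent-1-yn-3-one | C=C(C)[C@H]1C[C@@]1(C)[C@H](O[Si](CC)(CC)CC)CC(=O)C#C[Si](C)(C)Cc1ccccc1
F3 | step 9 | (1R,8aR)-4-[benzyl(dimethyl)silyl]-6,8a-dimethyl-1-[(triethylsilyl)oxy]-1,2,8,8a-tetrahydroazulen-3(5H)-one | CC[Si](CC)(CC)O[C@@H]1CC(=O)C2=C([Si](C)(C)Cc3ccccc3)CC(C)=CC[C@]21C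
F4 | step 9 | (1R,3R,8aR)-4-[benzyl(dimethyl)silyl]-6,8a-dimethyl-3-(propan-2-yl)-1-[(triethylsilyl)oxy]-1,2,3,5,8,8a-hexahydroazulen-3-ol | CC[Si](CC)(CC)O[C@@H]1C[C@@](O)(C(C)C)C2=C([Si](C)(C)Cc3ccccc3)CC(C)=CC[C@]21C
F5 | step 11 | (1R,3R,8aR)-6,8a-dimethyl-3-(propan-2-yl)-1,2,3,5,8,8a-hexahydroazulene-1,3-diol | O[C@@H]1C[C@@](O)(C(C)C)C2=CCC(C)=CC[C@]21C
F6 | step 11 | (1R,3R,8aR)-3-hydroxy-6,8a-dimethyl-3-(propan-2-yl)-1,2,3,5,8,8a-hexahydroazulen-1-yl (2Z)-2-methylbut-2-enoate | C/C=C(/C)C(=O)O[C@@H]1C[C@@](O)(C(C)C)C2=CCC(C)=CC[C@]21C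
F7 | step 11 | 3a,4-α-epoxide of F6 (oxygen on the face of the C3 hydroxyl) | C/C=C(/C)C(=O)O[C@@H]1C[C@@](O)(C(C)C)[C@]23O[C@@H]3CC(C)=CC[C@]21C
F8 | step 11 | (1R,3R,3aS,4R,8aR)-3,4-dihydroxy-6,8a-dimethyl-3-(propan-2-yl)-1,2,3,3a,4,5,8,8a-octahydroazulen-1-yl (2Z)-2-methylbut-2-enoate | C/C=C(/C)C(=O)O[C@@H]1C[C@@](O)(C(C)C)[C@@H]2[C@H](O)CC(C)=CC[C@]21C
F9 | step 6 | (3R,4Z)-3-hydroxy-4,6-dimethyl-1-[(4S)-4-(propan-2-yl)-2-sulfanylidene-1,3-thiazolidin-3-yl]hepta-4,6-dien-1-one | C=C(C)\C=C(C)/[C@H](O)CC(=O)N1[C@@H](C(C)C)CSC1=S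
F10 | step 6 | (3R,4Z)-3-hydroxy-N-methoxy-N,4,6-trimethylhepta-4,6-dienamide | C=C(C)\C=C(C)/[C@H](O)CC(=O)N(C)OC
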